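(The constants used here were chosen freely; the flask was simulated.)

The half-life of E by its decay to X alone in autumn is 0.47 h, and that short life starts this examination.

    J + E ⇌ L + Q (K1 = 18, k1 = 0.0075 M⁻¹ s⁻¹)
    Q + E ⇌ L + Z (K2 = 2.8, k2 = 0.012 M⁻¹ s⁻¹)
    L → D (k3 = 3.0 × 10⁻⁴ s⁻¹)
    J + Q → J.Q (k4 = 5.0 × 10⁻⁴ M⁻¹ s⁻¹)
    E → X (k5 = 4.1 × 10⁻⁴ s⁻¹)

common to all: L 5.00 equiv; time 8.0 h

| flask | J | E | remark |
|---|---|---|---|
| dusk | 0.070 M | 0.700 equiv (fed, over 3.0 h) | all else is in the flask from the start; the feed brings no volume worth counting |
| summer | 0.070 M (fed, over 3.0 h) | 0.700 equiv | all else is in the flask from the start; the feed brings no volume worth counting |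
| autumn | 0.070 M | 0.700 equiv | everything together at the start |

- in percentages every species weighs as the J in it: one J.Q counts as two
- run time (dusk): 8.0 h

* which flask leads in share of Q in Q plus Z ("all alike" within 1.5 percentage points) (dusk / summer / autumn / all alike)
* share of Q in Q plus Z at the end, dusk
* share of Q in Q plus Z at the end, summer
* share of Q in Q plus Z at the end, autumn

**Which reagent do you balance first?** E, the limiting reagent, at 0.700 equiv to J. While it flows into dusk, what enters also leaves, so, taking cE as steady, the feed equals cE times a sink: the decay to X plus the first exchange with J. With J counted as charged, and the E taken by Q left out, the sink is 9.35 × 10⁻⁴ s⁻¹, so cE stands near 0.00485 M.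

**Why should Q care?** Q meets E with the constant 0.012 M⁻¹ s⁻¹. What counts is the second-exchange dose, that constant times the area under cE over time, which is 0.629. With the sink held fixed, that area is the charge over the sink whether E is fed or charged at once, so by this reckoning autumn receives the same dose.

**Then dusk and autumn should match?** No, and here is the weak spot: L turns Z back into Q. At charged L in autumn, the half-life of Z by that return is 0.128 h, shorter than the half-life of E by its decay alone, so in this reckoning Z goes back while E is present. By the end of the dusk feed, reckoning from the decay of L by itself, that half-life has grown to 3.28 h, much longer than at the start.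

**Your number for dusk?** In dusk, Q arrives steadily through the feed, so the average Q feels half the dose. Ignoring the return and the loss of Q to J.Q, my estimate of the share of Q in dusk is 76.1 %. I place autumn above dusk, and I give no number for summer.

The forecast named autumn as leader, with 62 % for dusk, 79 % for summer and 87 % for autumn, on the ground that “Z forms in quantity only when E is still around after L has gone; dosing E late does exactly that and hurts the Q share most”.

The simulation gives 77.1 % for dusk, 88.9 % for summer and 90.5 % for autumn, so autumn leads.

In dusk, L went to D earlier than E went to X, with half of each step's turnover up to the end done by 0.707 h and 1.86 h, while mean cE over the first 3.0 h was 0.00465 M against my 0.00485 M. From 4.00 h to 8.00 h in dusk, Z went from 5.07 % to 4.76 % while Q fell from 21.1 % to 16.0 % and J.Q grew to 21.5 %, so Z over Q rose from 0.240 to 0.297, against a half dose of 0.315 reckoned without that fall of Q. The neighbour of dusk with 1.20 equiv of E has, with the same sink, a dose of 1.08, the half-dose rule gives it 64.9 %, and it ended at 68.3 %.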